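**Retrosynthetic overview**
1. Last bond: the tertiary C–OOH bond (with the alkene moving into the (2E,4E)-diene) is made by light-driven aerobic hydroperoxidation of skipped diene 22.
2. The acetate and the enone are set late; the cis C1' centre comes from decarboxylative ketonisation of β-keto acid 17 (proton anti to the 5'-methyl).
3. The ring A–ring C bond and the tertiary alcohol come from epoxide 14, opened at C2 by the tethered β-keto ester of ring C (temporary δ-lactone 16).
4. Ring C (keto ester 4) comes from (R)-pulegone by Favorskii contraction and ozonolysis; ring A (alcohol 13) comes from (R)-limonene by ozonolysis/aldol contraction, King degradation and boryl-Heck/Suzuki prenylation.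
5. Ring order: ring C (step 1) and ring A (step 4) are made separately; the lactone ring closes in step 9 and is excised in step 10.

Locants: ring A = cyclopentane (C1 carbinol carbon, C2 bears ring C, C4 bears the side chain); ring C = cyclopentenone (C1' bonded to ring A, C2' carbonyl, C5' CHMe). Target read from the SMILES as (1R,2S,4S,1'S,5'R), side chain (2E,4E).

**Step 1**
Reactants: 1 (R)-(+)-pulegone
Product: 3 methyl (1S,5R)-5-methyl-2-(propan-2-ylidene)cyclopentane-1-carboxylate, via pulegone dibromide 2 (not isolated)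
Conditions: Br2, AcOH, 0 °C; then NaOMe, MeOH, 65 °C
Reagents that add atoms: sodium methoxide, [Na+].[O-]C
Why: Favorskii rearrangement of the dibromo ketone (α'-enolate closes a cyclopropanone, methoxide opens it, bromide loss restores the isopropylidene) contracts the ring without touching the methyl stereocentre; the ester-bearing carbon (trans major) is erased later.

**Step 2**
Reactants: 3 methyl pulegenate
Product: 4 methyl (1S,2R)-2-methyl-5-oxocyclopentane-1-carboxylate
Conditions: O3, CH2Cl2/MeOH, −78 °C; Me2S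
Reagents that add atoms: ozone, [O-][O+]=O
Why: Ozonolysis of the tetrasubstituted alkene with reductive work-up gives the β-keto ester; the methyl stereocentre (R) is untouched and the α-carbon is an enolisable centre of no consequence.

**Step 3**
Reactants: 5 (R)-(+)-limonene
Product: 6 (3R)-6-oxo-3-(prop-1-en-2-yl)heptanal
Conditions: O3 (1.0 equiv), CH2Cl2/MeOH, −78 °C; Me2S
Reagents that add atoms: ozone, [O-][O+]=O
Why: Chemoselective ozonolysis of the more electron-rich trisubstituted ring alkene over the isopropenyl group; the stereocentre is not involved.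

**Step 4**
Reactants: 6 (3R)-6-oxo-3-(prop-1-en-2-yl)heptanal
Product: 7 1-[(4S)-4-(prop-1-en-2-yl)cyclopent-1-en-1-yl]ethan-1-one
Conditions: piperidine, AcOH, PhMe, 110 °C (−H2O)
Reagents that add atoms: none
Why: Intramolecular aldol condensation (internal α-CH2 of the methyl ketone onto the aldehyde, then dehydration) forms ring A; the stereocentre is remote from the reacting carbons and becomes 4S only by CIP priority change.

**Step 5**
Reactants: 7 1-[(4S)-4-(prop-1-en-2-yl)cyclopent-1-en-1-yl]ethan-1-one
Product: 9 methyl (4S)-4-(prop-1-en-2-yl)cyclopent-1-ene-1-carboxylate, via acylmethylpyridinium iodide 8 (not isolated)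
Conditions: I2, pyridine, 95 °C; then NaOMe, MeOH, 65 °C
Reagents that add atoms: sodium methoxide, [Na+].[O-]C
Why: Ortoleva–King reaction followed by haloform-type cleavage of the acylmethylpyridinium salt by methoxide removes the methyl carbon and gives the ester without oxidants that attack alkenes.

**Step 6**
Reactants: 9 methyl (4S)-4-(prop-1-en-2-yl)cyclopent-1-ene-1-carboxylate; 10 1-bromo-3-methylbut-2-ene (prenyl bromide)
Product: 12 methyl (4S)-4-[(2E)-6-methylhepta-2,5-dien-2-yl]cyclopent-1-ene-1-carboxylate, via alkenyl catecholboronate 11 (not isolated)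
Conditions: Pd2(dba)3, tBu(3,5-tBu2C6H3)2P, B-chlorocatecholborane, Cy2NMe, PhCF3, 70 °C; then 10, Pd(PPh3)4, NaOMe, MeOH, 50 °C
Reagents that add atoms: none
Why: Boryl-Heck reaction borylates the terminal carbon of the 1,1-disubstituted alkene with boron trans to the ring (E), and Suzuki–Miyaura allyl–alkenyl coupling at the primary carbon of prenyl bromide keeps that geometry to give the skipped diene; the enoate alkene is inert.

**Step 7**
Reactants: 12 methyl (4S)-4-[(2E)-6-methylhepta-2,5-dien-2-yl]cyclopent-1-ene-1-carboxylate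
Product: 13 [(4S)-4-[(2E)-6-methylhepta-2,5-dien-2-yl]cyclopent-1-en-1-yl]methanol
Conditions: iBu2AlH, CH2Cl2, −78 °C
Reagents that add atoms: none
Why: 1,2-Reduction of the conjugated ester by the aluminium hydride gives the allylic alcohol that directs the next step; no stereocentre is affected.

**Step 8**
Reactants: 13 [(4S)-4-[(2E)-6-methylhepta-2,5-dien-2-yl]cyclopent-1-en-1-yl]methanol
Product: 14 [(1S,3S,5S)-3-[(2E)-6-methylhepta-2,5-dien-2-yl]-6-oxabicyclo[3.1.0]hexan-1-yl]methanol
Conditions: VO(acac)2 (3 mol%), tBuOOH, PhMe, 0 °C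
Reagents that add atoms: tert-butyl hydroperoxide, CC(C)(C)OO
Why: Hydroxyl-directed vanadium-catalysed epoxidation (Sharpless–Michaelson type) oxidises only the allylic-alcohol alkene and delivers oxygen anti to the C4 side chain (steric control by the limonene-derived centre; about 4:1 expected, minor syn-epoxide removed by chromatography).

**Step 9**
Reactants: 14 epoxy alcohol; 4 methyl (1S,2R)-2-methyl-5-oxocyclopentane-1-carboxylate
Product: 16 spiro-δ-lactone alcohol, via tethered epoxy β-keto ester 15 (not isolated)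
Conditions: DMAP (0.3 equiv), PhMe, 110 °C, 5 Å MS; then DBU, LiOTf, 80 °C
Reagents that add atoms: none
Why: DMAP-catalysed transesterification of the β-keto ester (through its acylketene) tethers ring C to the primary alcohol, and the enolate then opens the epoxide at the secondary carbon with inversion (intramolecular Stork-type epoxide C-alkylation, 6-endo because the fully substituted carbon is blocked), so the new C–C bond is cis to the side chain and trans to the tertiary alcohol; the spiro-carbon configuration does not matter.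

**Step 10**
Reactants: 16 spiro-δ-lactone alcohol
Product: 18 (1R,2S,4S)-1-(hydroxymethyl)-4-[(2E)-6-methylhepta-2,5-dien-2-yl]-2-[(1S,2R)-2-methyl-5-oxocyclopentyl]cyclopentan-1-ol, via β-keto acid 17 (not isolated)
Conditions: Me3SnOH, ClCH2CH2Cl, 70 °C; then 0.1 M HCl, 0 °C; PhMe, 40 °C
Reagents that add atoms: none
Why: Mild Me3SnOH lactone hydrolysis (chosen to avoid retro-Claisen ring opening) followed by β-keto acid decarboxylation through the enol, which is protonated on the face opposite the adjacent methyl (kinetic ketonisation), sets the cis ring A/C5'–Me relationship under control of the pulegone-derived centre.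

**Step 11**
Reactants: 18 saturated keto diol
Product: 21 (1R,2S,4S)-1-(hydroxymethyl)-4-[(2E)-6-methylhepta-2,5-dien-2-yl]-2-[(1S,5R)-5-methyl-2-oxocyclopent-3-en-1-yl]cyclopentan-1-ol, via tris(trimethylsilyl) enol ether 19 (not isolated), via bis(trimethylsilyl) enone 20 (not isolated)
Conditions: LiN(SiMe3)2, Me3SiCl, THF, −78 °C; Pd(OAc)2, MeCN, 23 °C; then aq. citric acid, MeOH
Reagents that add atoms: none
Why: Saegusa–Ito oxidation: kinetic enolisation with in situ silylation removes only the unhindered C3' proton (the cis C1' centre is never enolised), Pd(OAc)2 converts the enol ether into the C3'=C4' enone, and the O-silyl ethers are cleaved on acidic work-up.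

**Step 12**
Reactants: 21 enone diol
Product: 22 [(1R,2S,4S)-1-hydroxy-4-[(2E)-6-methylhepta-2,5-dien-2-yl]-2-[(1S,5R)-5-methyl-2-oxocyclopent-3-en-1-yl]cyclopentyl]methyl acetate
Conditions: Ac2O, pyridine, CH2Cl2, 0 °C
Reagents that add atoms: acetic anhydride, CC(=O)OC(C)=O
Why: Selective acetylation of the primary alcohol (the tertiary alcohol is inert) under a base too weak to epimerise C1'.

**Step 13**
Reactants: 22 skipped-diene acetate
Product: 23 [(1R,2S,4S)-1-hydroxy-4-[(2E,4E)-6-hydroperoxy-6-methylhepta-2,4-dien-2-yl]-2-[(1S,5R)-5-methyl-2-oxocyclopent-3-en-1-yl]cyclopentyl]methyl acetate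
Conditions: O2 (1 atm), N-hydroxyphthalimide (20 mol%), diphenyl(2,4,6-trimethylbenzoyl)phosphine oxide (2 mol%), MeCN/PhCF3, 405 nm LEDs, 0 °C, to about 70% conversion
Reagents that add atoms: dioxygen, O=O
Why: Proposed new method: photoinitiated N-hydroxyphthalimide chain hydroperoxidation, in which the phthalimide-N-oxyl radical removes only the doubly allylic hydrogen (weakest C–H), the pentadienyl radical traps O2 reversibly at its two tertiary termini and the less hindered gem-dimethyl peroxyl is quenched fastest by N–OH, giving the conjugated (2E,4E)-dienyl tertiary hydroperoxide without touching any stereocentre; closest known reaction type is N-hydroxyphthalimide/O2 radical-chain autoxidation of 1,4-dienes (lipid-type peroxidation), here applied to an unsymmetrical tetra-alkylated skipped diene.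

**Compound list**
1 | (R)-(+)-pulegone, (5R)-5-methyl-2-(propan-2-ylidene)cyclohexan-1-one | C[C@@H]1CCC(=C(C)C)C(=O)C1 | starting material
2 | pulegone dibromide, (5R)-2-bromo-2-(2-bromopropan-2-yl)-5-methylcyclohexan-1-one (both C2 epimers) | C[C@@H]1CCC(Br)(C(C)(C)Br)C(=O)C1 | intermediate (not isolated)
3 | methyl (1S,5R)-5-methyl-2-(propan-2-ylidene)cyclopentane-1-carboxylate (methyl pulegenate; trans shown, some cis) | C[C@@H]1CCC(=C(C)C)[C@H]1C(=O)OC | intermediate
4 | methyl (1S,2R)-2-methyl-5-oxocyclopentane-1-carboxylate (trans; C1 enolisable) | C[C@@H]1CCC(=O)[C@H]1C(=O)OC | intermediate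
5 | (R)-(+)-limonene | CC1=CC[C@@H](CC1)C(C)=C | starting material
6 | (3R)-6-oxo-3-(prop-1-en-2-yl)heptanal | O=CC[C@@H](CCC(C)=O)C(C)=C | intermediate
7 | 1-[(4S)-4-(prop-1-en-2-yl)cyclopent-1-en-1-yl]ethan-1-one | CC(=O)C1=CC[C@H](C(C)=C)C1 | intermediate
8 | 1-{2-oxo-2-[(4S)-4-(prop-1-en-2-yl)cyclopent-1-en-1-yl]ethyl}pyridin-1-ium iodide | O=C(C[n+]1ccccc1)C1=CC[C@H](C(C)=C)C1.[I-] | intermediate (not isolated)
9 | methyl (4S)-4-(prop-1-en-2-yl)cyclopent-1-ene-1-carboxylate | COC(=O)C1=CC[C@H](C(C)=C)C1 | intermediate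
10 | 1-bromo-3-methylbut-2-ene (prenyl bromide) | CC(C)=CCBr | starting material
11 | methyl (4S)-4-[(1E)-1-(1,3,2-benzodioxaborol-2-yl)prop-1-en-2-yl]cyclopent-1-ene-1-carboxylate | COC(=O)C1=CC[C@H](/C(C)=C/B2Oc3ccccc3O2)C1 | intermediate (not isolated)
12 | methyl (4S)-4-[(2E)-6-methylhepta-2,5-dien-2-yl]cyclopent-1-ene-1-carboxylate | COC(=O)C1=CC[C@H](/C(C)=C/CC=C(C)C)C1 | intermediate
13 | [(4S)-4-[(2E)-6-methylhepta-2,5-dien-2-yl]cyclopent-1-en-1-yl]methanol | OCC1=CC[C@H](/C(C)=C/CC=C(C)C)C1 | intermediate
14 | [(1S,3S,5S)-3-[(2E)-6-methylhepta-2,5-dien-2-yl]-6-oxabicyclo[3.1.0]hexan-1-yl]methanol (epoxide trans to the side chain) | OC[C@@]12C[C@@H](/C(C)=C/CC=C(C)C)C[C@@H]1O2 | intermediate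
15 | [(1S,3S,5S)-3-[(2E)-6-methylhepta-2,5-dien-2-yl]-6-oxabicyclo[3.1.0]hexan-1-yl]methyl (1S,2R)-2-methyl-5-oxocyclopentane-1-carboxylate | C[C@@H]1CCC(=O)[C@H]1C(=O)OC[C@@]12C[C@@H](/C(C)=C/CC=C(C)C)C[C@@H]1O2 | intermediate (not isolated)
16 | spiro-δ-lactone alcohol: 7a'-hydroxy-5-methyl-6'-[(2E)-6-methylhepta-2,5-dien-2-yl]hexahydro-1'H-spiro[cyclopentane-1,4'-cyclopenta[c]pyran]-2,3'-dione; lactone cis-fused to ring A, OH trans to the spiro carbon, side chain cis to it, methyl carbon R, spiro carbon as formed by alkylation anti to methyl | O=C1OC[C@@]2(O)C[C@@H](/C(C)=C/CC=C(C)C)C[C@H]2[C@@]13C(=O)CC[C@H]3C | intermediate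
17 | β-keto acid: (2R)-1-[(1S,2R,4S)-2-hydroxy-2-(hydroxymethyl)-4-[(2E)-6-methylhepta-2,5-dien-2-yl]cyclopentyl]-2-methyl-5-oxocyclopentane-1-carboxylic acid | OC[C@@]1(O)C[C@@H](/C(C)=C/CC=C(C)C)C[C@H]1[C@]1(C(=O)O)C(=O)CC[C@H]1C | intermediate (not isolated)
18 | (1R,2S,4S)-1-(hydroxymethyl)-4-[(2E)-6-methylhepta-2,5-dien-2-yl]-2-[(1S,2R)-2-methyl-5-oxocyclopentyl]cyclopentan-1-ol (ring C substituents cis) | OC[C@@]1(O)C[C@@H](/C(C)=C/CC=C(C)C)C[C@H]1[C@H]1C(=O)CC[C@H]1C | intermediate
19 | tris(trimethylsilyl) derivative of 18: C2'-O-silyl enol ether (C2'=C3') plus both O-silyl ethers | C[Si](C)(C)OC[C@@]1(O[Si](C)(C)C)C[C@@H](/C(C)=C/CC=C(C)C)C[C@H]1[C@H]1C(O[Si](C)(C)C)=CC[C@H]1C | intermediate (not isolated)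
20 | bis(trimethylsilyl) ether of enone diol 21 | C[Si](C)(C)OC[C@@]1(O[Si](C)(C)C)C[C@@H](/C(C)=C/CC=C(C)C)C[C@H]1[C@H]1C(=O)C=C[C@H]1C | intermediate (not isolated)
21 | (1R,2S,4S)-1-(hydroxymethyl)-4-[(2E)-6-methylhepta-2,5-dien-2-yl]-2-[(1S,5R)-5-methyl-2-oxocyclopent-3-en-1-yl]cyclopentan-1-ol | OC[C@@]1(O)C[C@@H](/C(C)=C/CC=C(C)C)C[C@H]1[C@H]1C(=O)C=C[C@H]1C | intermediate
22 | [(1R,2S,4S)-1-hydroxy-4-[(2E)-6-methylhepta-2,5-dien-2-yl]-2-[(1S,5R)-5-methyl-2-oxocyclopent-3-en-1-yl]cyclopentyl]methyl acetate | CC(=O)OC[C@@]1(O)C[C@@H](/C(C)=C/CC=C(C)C)C[C@H]1[C@H]1C(=O)C=C[C@H]1C | intermediate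
23 | [(1R,2S,4S)-1-hydroxy-4-[(2E,4E)-6-hydroperoxy-6-methylhepta-2,4-dien-2-yl]-2-[(1S,5R)-5-methyl-2-oxocyclopent-3-en-1-yl]cyclopentyl]methyl acetate (CNP0204569.2) | CC(=O)OC[C@@]1(O)C[C@@H](/C(C)=C/C=C/C(C)(C)OO)C[C@H]1[C@H]1C(=O)C=C[C@H]1C | target

**Step count and risks**
Total steps: 13. Longest linear sequence: 11 (steps 3–13, from (R)-limonene); ring C is a two-step branch (steps 1–2).

Step 13 (the proposed new step) may give poor selectivity between the two tertiary termini, some E/Z erosion, or over-oxidation. Its fallback uses known chemistry, sets out from 22 and comes back at 23: the classical dye-sensitised singlet-oxygen ene reaction (Schenck ene; tetraphenylporphyrin, O2, CH2Cl2, −20 °C, green LEDs, partial conversion). A pericyclic singlet-oxygen pathway replaces the radical chain; 23 is separated from the other ene regioisomers by HPLC. This fallback makes no new compound (none F0).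

Step 9 may fail because the 6-endo epoxide opening by a tertiary β-keto ester enolate is slow. The fallback sets out from 14 and 4 and comes back at 16. The transesterification is run alone and 15 is isolated. It is condensed with benzylamine (AcOH cat., PhMe, molecular sieves) to the N-benzyl β-enamino ester F1. NaH in THF/DMPU then gives the more nucleophilic aza-enolate (Stork metalloenamine-type C-alkylation), which opens the epoxide to the spiro-lactone N-benzyl ketimine F2. Aqueous oxalic acid hydrolyses the imine to 16.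

Step 10 may fail through retro-Claisen opening of ring C or a poor cis:trans ratio in the ketonisation. The fallback sets out from 16 and comes back at 18. The lactone is opened by Ti(OiPr)4-catalysed transesterification in allyl alcohol to the allyl β-keto ester F3. Tsuji-type palladium-catalysed decarboxylative protonation (Pd(OAc)2, PPh3, HCO2H, Et3N, THF, 23 °C) then protonates the palladium enolate from the face opposite the methyl group.

**Further compounds**
F1 | step 9 | [(1S,3S,5S)-3-[(2E)-6-methylhepta-2,5-dien-2-yl]-6-oxabicyclo[3.1.0]hexan-1-yl]methyl (5R)-2-(benzylamino)-5-methylcyclopent-1-ene-1-carboxylate (N-benzyl β-enamino ester) | C[C@@H]1CCC(NCc2ccccc2)=C1C(=O)OC[C@@]12C[C@@H](/C(C)=C/CC=C(C)C)C[C@@H]1O2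
F2 | step 9 | spiro-lactone N-benzyl ketimine (N-benzyl imine of the ring C ketone of 16) | O=C1OC[C@@]2(O)C[C@@H](/C(C)=C/CC=C(C)C)C[C@H]2[C@@]13C(=NCc2ccccc2)CC[C@H]3C
F3 | step 10 | allyl β-keto ester: prop-2-en-1-yl (2R)-1-[(1S,2R,4S)-2-hydroxy-2-(hydroxymethyl)-4-[(2E)-6-methylhepta-2,5-dien-2-yl]cyclopentyl]-2-methyl-5-oxocyclopentane-1-carboxylate | OC[C@@]1(O)C[C@@H](/C(C)=C/CC=C(C)C)C[C@H]1[C@]1(C(=O)OCC=C)C(=O)CC[C@H]1C
F0 | step 13 | none | none
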